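**Retrosynthetic overview**
1. The 3‑OH is unmasked last (THP off under weak acid), after acetylation of O‑4. The mono‑acetate regiochemistry is therefore fixed by orthogonal O‑3 (THP) / O‑4 (allyl) protection, not by a selective acylation.
2. The Ar–CH2–CH2–Ar′ bridge comes from a stilbene (Wittig), reduced by a Rh‑catalysed hydrogenation that spares the prenyl alkene. The O‑allyl group is removed with Pd(0) before that hydrogenation.
3. Ring A ylide precursor: 4‑bromo‑3,5‑dimethoxybenzyl alcohol plus prenyl bromide (Br/Li exchange, then alkylation).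
4. Ring B aldehyde: 2,3,4‑trihydroxybenzaldehyde, functionalised in order of OH reactivity – O‑4 allyl (most acidic), O‑3 THP (free OH), O‑2 methyl (chelated OH, last).
5. No ring is formed: both benzene rings are bought intact, and the oxane ring of the THP group is temporary.

Assumption: the target has no stereocentre and no stereogenic double bond, so the achiral compound is the "single enantiomer"; THP intermediates are carried as racemates and the stilbene as an E/Z mixture, and both elements disappear before the target.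

**Route**

Step 1
Reactants: 1 (4-bromo-3,5-dimethoxyphenyl)methanol
Product: 3 [3,5-dimethoxy-4-(3-methylbut-2-en-1-yl)phenyl]methanol, via dilithiated alcohol 2 (not isolated)
Conditions: n‑BuLi (2.1 equiv), THF, −78 °C, 30 min; prenyl bromide (1.3 equiv), −78 → 0 °C; H2O quench
Reagents that add atoms: prenyl bromide (1-bromo-3-methylbut-2-ene), CC(C)=CCBr
Why: After O‑deprotonation, bromine–lithium exchange gives the aryllithium at the only possible position (between the two OMe groups), and its SN2 alkylation by the primary allylic bromide installs the prenyl group; no stereocentre is formed.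

Step 2
Reactants: 3 [3,5-dimethoxy-4-(3-methylbut-2-en-1-yl)phenyl]methanol
Product: 5 {[3,5-dimethoxy-4-(3-methylbut-2-en-1-yl)phenyl]methyl}(triphenyl)phosphonium bromide, via benzyl bromide 4 (not isolated)
Conditions: CBr4 (1.05 equiv), PPh3 (1.1 equiv), CH2Cl2, 0 °C; then PPh3 (1.2 equiv), toluene, 90 °C; salt filtered off
Reagents that add atoms: carbon tetrabromide, BrC(Br)(Br)Br; triphenylphosphine, c1ccc(cc1)P(c1ccccc1)c1ccccc1
Why: The Appel bromination is neutral towards the prenyl alkene, and the benzylic bromide is quaternised in the same flask by further PPh3 (SN2) to give the Wittig salt.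

Step 3
Reactants: 6 2,3,4-trihydroxybenzaldehyde
Product: 7 2,3-dihydroxy-4-(prop-2-en-1-yloxy)benzaldehyde
Conditions: allyl bromide (1.05 equiv), NaHCO3 (1.5 equiv), NaI (0.2 equiv), DMF, 40 °C, N2
Reagents that add atoms: allyl bromide, C=CCBr
Why: In this Williamson etherification bicarbonate ionises only the 4‑OH (para to CHO, most acidic), while the 2‑OH is held in the hydrogen bond to the aldehyde, so mono‑allylation occurs at O‑4.

Step 4
Reactants: 7 2,3-dihydroxy-4-(prop-2-en-1-yloxy)benzaldehyde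
Product: 8 2-hydroxy-3-(oxan-2-yloxy)-4-(prop-2-en-1-yloxy)benzaldehyde (racemic)
Conditions: 3,4‑dihydro‑2H‑pyran (2 equiv), PPTS (0.1 equiv), CH2Cl2, rt
Reagents that add atoms: 3,4-dihydro-2H-pyran, C1=COCCC1
Why: Acid‑catalysed tetrahydropyranylation takes the free 3‑OH while the chelated 2‑OH stays untouched; the acetal stereocentre forms unselectively (racemate) and is removed in step 10.

Step 5
Reactants: 8 2-hydroxy-3-(oxan-2-yloxy)-4-(prop-2-en-1-yloxy)benzaldehyde
Product: 9 2-methoxy-3-(oxan-2-yloxy)-4-(prop-2-en-1-yloxy)benzaldehyde (racemic)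
Conditions: MeI (3 equiv), K2CO3 (2 equiv), DMF, 40 °C
Reagents that add atoms: iodomethane, CI
Why: Williamson methylation of the last, chelated phenol proceeds under carbonate/DMF conditions to which the allyl ether and the THP acetal are inert.

Step 6
Reactants: 5 {[3,5-dimethoxy-4-(3-methylbut-2-en-1-yl)phenyl]methyl}(triphenyl)phosphonium bromide; 9 2-methoxy-3-(oxan-2-yloxy)-4-(prop-2-en-1-yloxy)benzaldehyde
Product: 11 1-{2-[3,5-dimethoxy-4-(3-methylbut-2-en-1-yl)phenyl]ethenyl}-2-methoxy-3-(oxan-2-yloxy)-4-(prop-2-en-1-yloxy)benzene (E/Z mixture; racemic), via phosphonium ylide 10 (not isolated)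
Conditions: 5 (1.15 equiv), KOtBu (1.15 equiv), THF, 0 °C; then 9, 0 °C → rt
Reagents that add atoms: none
Why: Wittig olefination of the semi‑stabilised benzylic ylide with the aryl aldehyde forms the bridge C=C bond, and the E/Z ratio does not matter because both isomers are hydrogenated in step 8.

Step 7
Reactants: 11 1-{2-[3,5-dimethoxy-4-(3-methylbut-2-en-1-yl)phenyl]ethenyl}-2-methoxy-3-(oxan-2-yloxy)-4-(prop-2-en-1-yloxy)benzene
Product: 12 4-{2-[3,5-dimethoxy-4-(3-methylbut-2-en-1-yl)phenyl]ethenyl}-3-methoxy-2-(oxan-2-yloxy)phenol (E/Z mixture; racemic)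
Conditions: Pd(PPh3)4 (5 mol%), morpholine (5 equiv), THF, rt
Reagents that add atoms: none
Why: In this Tsuji–Trost deallylation Pd(0) ionises the aryl allyl ether and morpholine traps the π‑allyl unit, while the prenyl group (no leaving group), stilbene and THP acetal are inert; it must precede step 8 because an O‑allyl group would be hydrogenated.

Step 8
Reactants: 12 4-{2-[3,5-dimethoxy-4-(3-methylbut-2-en-1-yl)phenyl]ethenyl}-3-methoxy-2-(oxan-2-yloxy)phenol
Product: 13 4-{2-[3,5-dimethoxy-4-(3-methylbut-2-en-1-yl)phenyl]ethyl}-3-methoxy-2-(oxan-2-yloxy)phenol (racemic)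
Conditions: H2 (1–3 atm), RhCl(PPh3)3 (5–10 mol%), toluene/THF 2:1, rt → 40 °C; stopped when the stilbene is consumed
Reagents that add atoms: none
Why: Homogeneous hydrogenation with Wilkinson's catalyst reduces the 1,2‑disubstituted, aryl‑conjugated alkene much faster than the trisubstituted prenyl alkene and leaves the acetal alone; no stereocentre is formed.

Step 9
Reactants: 13 4-{2-[3,5-dimethoxy-4-(3-methylbut-2-en-1-yl)phenyl]ethyl}-3-methoxy-2-(oxan-2-yloxy)phenol
Product: 14 4-{2-[3,5-dimethoxy-4-(3-methylbut-2-en-1-yl)phenyl]ethyl}-3-methoxy-2-(oxan-2-yloxy)phenyl acetate (racemic)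
Conditions: Ac2O (1.5 equiv), pyridine (3 equiv), DMAP (5 mol%), CH2Cl2, 0 °C → rt
Reagents that add atoms: acetic anhydride, CC(=O)OC(C)=O
Why: DMAP‑catalysed O‑acylation of the only free phenol places the acetate on O‑4 unambiguously, because O‑3 is blocked as the THP ether.

Step 10
Reactants: 14 4-{2-[3,5-dimethoxy-4-(3-methylbut-2-en-1-yl)phenyl]ethyl}-3-methoxy-2-(oxan-2-yloxy)phenyl acetate
Product: 15 4-{2-[3,5-dimethoxy-4-(3-methylbut-2-en-1-yl)phenyl]ethyl}-2-hydroxy-3-methoxyphenyl acetate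
Conditions: AcOH/THF/H2O 4:2:1, 40 °C; evaporation with toluene, no basic wash
Reagents that add atoms: none
Why: Mild acid‑catalysed hydrolysis of the aryl THP acetal runs under base‑free conditions in which the aryl acetate neither hydrolyses nor migrates to O‑3 and the prenyl alkene is not protonated.

**Compound list**
1 | (4-bromo-3,5-dimethoxyphenyl)methanol | COc1cc(CO)cc(OC)c1Br | starting material
2 | lithium (4-lithio-3,5-dimethoxyphenyl)methanolate (O,C‑dilithio species, formed in situ) | [Li]OCc1cc(OC)c([Li])c(OC)c1 | intermediate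
3 | [3,5-dimethoxy-4-(3-methylbut-2-en-1-yl)phenyl]methanol | COc1cc(CO)cc(OC)c1CC=C(C)C | intermediate
4 | 5-(bromomethyl)-1,3-dimethoxy-2-(3-methylbut-2-en-1-yl)benzene (formed in situ) | COc1cc(CBr)cc(OC)c1CC=C(C)C | intermediate
5 | {[3,5-dimethoxy-4-(3-methylbut-2-en-1-yl)phenyl]methyl}(triphenyl)phosphonium bromide | COc1cc(C[P+](c2ccccc2)(c2ccccc2)c2ccccc2)cc(OC)c1CC=C(C)C.[Br-] | intermediate
6 | 2,3,4-trihydroxybenzaldehyde | O=Cc1ccc(O)c(O)c1O | starting material
7 | 2,3-dihydroxy-4-(prop-2-en-1-yloxy)benzaldehyde | O=Cc1ccc(OCC=C)c(O)c1O | intermediate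
8 | 2-hydroxy-3-(oxan-2-yloxy)-4-(prop-2-en-1-yloxy)benzaldehyde (racemic at the acetal carbon) | O=Cc1ccc(OCC=C)c(OC2CCCCO2)c1O | intermediate
9 | 2-methoxy-3-(oxan-2-yloxy)-4-(prop-2-en-1-yloxy)benzaldehyde (racemic) | COc1c(C=O)ccc(OCC=C)c1OC1CCCCO1 | intermediate
10 | {[3,5-dimethoxy-4-(3-methylbut-2-en-1-yl)phenyl]methylidene}(triphenyl)phosphorane (ylide, formed in situ) | COc1cc(C=P(c2ccccc2)(c2ccccc2)c2ccccc2)cc(OC)c1CC=C(C)C | intermediate
11 | 1-{2-[3,5-dimethoxy-4-(3-methylbut-2-en-1-yl)phenyl]ethenyl}-2-methoxy-3-(oxan-2-yloxy)-4-(prop-2-en-1-yloxy)benzene (E/Z mixture, racemic) | COc1cc(C=Cc2ccc(OCC=C)c(OC3CCCCO3)c2OC)cc(OC)c1CC=C(C)C | intermediate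
12 | 4-{2-[3,5-dimethoxy-4-(3-methylbut-2-en-1-yl)phenyl]ethenyl}-3-methoxy-2-(oxan-2-yloxy)phenol (E/Z mixture, racemic) | COc1cc(C=Cc2ccc(O)c(OC3CCCCO3)c2OC)cc(OC)c1CC=C(C)C | intermediate
13 | 4-{2-[3,5-dimethoxy-4-(3-methylbut-2-en-1-yl)phenyl]ethyl}-3-methoxy-2-(oxan-2-yloxy)phenol (racemic) | COc1cc(CCc2ccc(O)c(OC3CCCCO3)c2OC)cc(OC)c1CC=C(C)C | intermediate
14 | 4-{2-[3,5-dimethoxy-4-(3-methylbut-2-en-1-yl)phenyl]ethyl}-3-methoxy-2-(oxan-2-yloxy)phenyl acetate (racemic) | COc1cc(CCc2ccc(OC(C)=O)c(OC3CCCCO3)c2OC)cc(OC)c1CC=C(C)C | intermediate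
15 | 4-{2-[3,5-dimethoxy-4-(3-methylbut-2-en-1-yl)phenyl]ethyl}-2-hydroxy-3-methoxyphenyl acetate (achiral) | COc1cc(CCc2ccc(OC(C)=O)c(O)c2OC)cc(OC)c1CC=C(C)C | target

**Totals**
Total step count: 10. Longest linear sequence: 8 steps (6 → 15, steps 3–10); the ring A branch (steps 1–2) joins at step 6.

**Steps most likely to fail, with fallbacks**

Step 3 (mono‑allylation of one of three phenols in an air‑sensitive substrate; over‑alkylation or O‑3 alkylation possible). The fallback sets out from 6 and ties O‑3/O‑4 together first. Dichlorodiphenylmethane (Ph2O, 170 °C) gives 4-hydroxy-2,2-diphenyl-1,3-benzodioxole-5-carbaldehyde F1. Methylation of the remaining 2‑OH (MeI, K2CO3, DMF) gives 4-methoxy-2,2-diphenyl-1,3-benzodioxole-5-carbaldehyde F2. Ketal hydrolysis (AcOH/H2O, reflux) gives 3,4-dihydroxy-2-methoxybenzaldehyde F3. Bicarbonate‑controlled allylation of its para‑OH (allyl bromide, NaHCO3, NaI, DMF) gives 3-hydroxy-2-methoxy-4-(prop-2-en-1-yloxy)benzaldehyde F4. DHP/PPTS on the single remaining OH then comes back to the route at 9.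

Step 8 (partial reduction of the prenyl alkene, or sluggish reduction of the E‑stilbene). The fallback reduces the bridge before the prenyl group exists and sets out from 1. PPh3·HBr (MeCN, reflux) gives [(4-bromo-3,5-dimethoxyphenyl)methyl](triphenyl)phosphonium bromide F5. KOtBu gives the ylide [(4-bromo-3,5-dimethoxyphenyl)methylidene](triphenyl)phosphorane F6, which with 9 gives 1-[2-(4-bromo-3,5-dimethoxyphenyl)ethenyl]-2-methoxy-3-(oxan-2-yloxy)-4-(prop-2-en-1-yloxy)benzene F7. Pd(PPh3)4/morpholine gives 4-[2-(4-bromo-3,5-dimethoxyphenyl)ethenyl]-3-methoxy-2-(oxan-2-yloxy)phenol F8. Diimide (TsNHNH2, NaOAc, DME/H2O, reflux), which leaves ArBr and the THP group alone, gives 4-[2-(4-bromo-3,5-dimethoxyphenyl)ethyl]-3-methoxy-2-(oxan-2-yloxy)phenol F9. A Stille coupling with tributyl(3-methylbut-2-en-1-yl)stannane (Pd catalyst, DMF, 100 °C) installs the prenyl group and comes back to the route at 13.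

Step 10 (loss of the acetate, or its migration to O‑3, while the neighbouring phenol is released). The fallback sets out from 13 and reverses the order of the last two operations. The same aqueous AcOH removes the THP group to give 4-{2-[3,5-dimethoxy-4-(3-methylbut-2-en-1-yl)phenyl]ethyl}-3-methoxybenzene-1,2-diol F10. This catechol is mono‑acetylated under neutral conditions with vinyl acetate and immobilised Candida antarctica lipase B (MTBE, 40 °C). The 3‑OH, flanked by two ortho substituents, is expected to be left alone, and the sequence comes back to the route at 15.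

**Further compounds**
F1 | step 3 | 4-hydroxy-2,2-diphenyl-1,3-benzodioxole-5-carbaldehyde | O=Cc1ccc2OC(c3ccccc3)(c3ccccc3)Oc2c1O
F2 | step 3 | 4-methoxy-2,2-diphenyl-1,3-benzodioxole-5-carbaldehyde | COc1c(C=O)ccc2OC(c3ccccc3)(c3ccccc3)Oc12
F3 | step 3 | 3,4-dihydroxy-2-methoxybenzaldehyde | COc1c(C=O)ccc(O)c1O
F4 | step 3 | 3-hydroxy-2-methoxy-4-(prop-2-en-1-yloxy)benzaldehyde | COc1c(C=O)ccc(OCC=C)c1O
F5 | step 8 | [(4-bromo-3,5-dimethoxyphenyl)methyl](triphenyl)phosphonium bromide | COc1cc(C[P+](c2ccccc2)(c2ccccc2)c2ccccc2)cc(OC)c1Br.[Br-]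
F6 | step 8 | [(4-bromo-3,5-dimethoxyphenyl)methylidene](triphenyl)phosphorane | COc1cc(C=P(c2ccccc2)(c2ccccc2)c2ccccc2)cc(OC)c1Br
F7 | step 8 | 1-[2-(4-bromo-3,5-dimethoxyphenyl)ethenyl]-2-methoxy-3-(oxan-2-yloxy)-4-(prop-2-en-1-yloxy)benzene (E/Z mixture, racemic) | COc1cc(C=Cc2ccc(OCC=C)c(OC3CCCCO3)c2OC)cc(OC)c1Br
F8 | step 8 | 4-[2-(4-bromo-3,5-dimethoxyphenyl)ethenyl]-3-methoxy-2-(oxan-2-yloxy)phenol (E/Z mixture, racemic) | COc1cc(C=Cc2ccc(O)c(OC3CCCCO3)c2OC)cc(OC)c1Br
F9 | step 8 | 4-[2-(4-bromo-3,5-dimethoxyphenyl)ethyl]-3-methoxy-2-(oxan-2-yloxy)phenol (racemic) | COc1cc(CCc2ccc(O)c(OC3CCCCO3)c2OC)cc(OC)c1Br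
F10 | step 10 | 4-{2-[3,5-dimethoxy-4-(3-methylbut-2-en-1-yl)phenyl]ethyl}-3-methoxybenzene-1,2-diol | COc1cc(CCc2ccc(O)c(O)c2OC)cc(OC)c1CC=C(C)C
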